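## Analysis of the target

Compound 24 is a C22 meroterpenoid. A 5-hydroxy-2,6,6-trimethylcyclohex-2-enyl unit (ring A, C1'–C6') is joined through a five-carbon chain to an epoxycyclohexenediol (ring B, C1–C6) that carries the hydroxymethyl carbon C7 on C4. The chain consists of the C8 carbinol, the Z alkene C9=C10 with the methyl group on C10, and the E alkene C11=C12. There are seven stereocentres. C5' (R) and C1' (S) are cis across the quaternary C6'. C8 (S) stands on the fully substituted oxirane carbon C1 (R), and C2 (S) completes the oxirane. The carbinols C3 (R) and C6 (S) are cis to each other and both anti to the oxirane oxygen.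

Ring A is too far from C8 to pass on stereochemical information, so each half needs its own source of absolute configuration. C8, C1, C2, C3 and C6 are close enough to be set from one another.

The sensitive groups are:
- the C8 carbinol, which is allylic to a diene and ionises easily while an arene or dienone sits on C1;
- the Z trisubstituted alkene;
- the oxirane flanked by three carbinols, open to Payne migration in base and to opening in acid;
- the C1' methine, which can epimerise or move the ring alkene into conjugation at the aldehyde oxidation level.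

The difficulty is concentrated in the contiguous C8–C1–C2 array on a quaternary carbon and in placing both ring carbinols anti to the oxirane. The plan rests on one feature: C3 and C6 carry oxygen in a 1,4 relation and C1 and C4 carry carbon in a 1,4 relation. This is the pattern of a 2,5-disubstituted p-benzoquinone whose C1=C2 enone alkene has been epoxidised and whose two carbonyls have been reduced. The C8 hydroxyl sits on the carbon attached to C1, where its alkoxide can hand a peroxide to C2.

## Retrosynthetic reasoning

The two silyl ethers of 23 are removed last. A primary TBS ether on C7 and a TES ether on the neopentyl C5' oxygen both leave under buffered fluoride, so the epoxy tetraol never meets strong base or acid.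

The C3 and C6 carbinols of 23 are traced back to carbonyl groups, through 22 and 21 to the epoxy enone ketal 20. The two C–H bonds are cut separately because in 20 one carbonyl is free and the other is masked as a ketal. Each reduction can then be controlled by what is already present: the C8 hydroxyl and the oxirane for C6, the oxirane for C3.

The oxirane of 20 is cut at both C–O bonds to give the quinone monoketal 18. This is the central disconnection. It removes one ring and two stereocentres in one operation and leaves a flat dienone whose only stereocentre near ring B is C8. The forward reaction must choose one of two enone arms and one of two faces. The arm is decided by β-substitution, the face by C8.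

The dienone 18 is the dearomatised form of the p-methoxyphenol 17, which comes from its silyl ether 16. Cutting the C3–OMe bond converts ring B into a benzene ring, so all ring-B carbons and their substituents are bought as a commercial arene.

In 16 the chain is cut at the C10–C11 single bond between the two alkenes. This is the most convergent cut. It divides the molecule into the iodoalkenyl carbinol 15 and the alkenylboronate 7, and a stereoretentive cross-coupling carries both alkene geometries over unchanged.

The Z iodoalkene 15 is traced back to the propargylic alcohol 13. Hydrometallation directed by the C8 alkoxide puts the metal, and then iodine, cis to the carbinol; after coupling this is the required 9Z geometry. The alcohol 13 is cut at C8–C9 to the aldehyde 12 and a C3 alkyne, and this addition is where C8 is set.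

The aldehyde 12 is reached from 8 through 9, 10 and 11. The ortho methyl ether is exchanged for a silyl ether while the formyl group is still there to direct the cleavage. The bromide is then replaced by the protected hydroxymethyl group C7.

The boronate 7 comes from the aldehyde 6 by a one-carbon olefination that sets 11E. The aldehyde 6 comes from the hydroxy acetate 3 through 4 and 5. Ring A of 3 is cut at C1'–C6' to the epoxide 2, made from 1. The oxirane stereocentre of 2 becomes C5' and controls C1' in the ring closure.

## Alternatives that were turned down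

Alternative 1: The disconnection is the C1'–C6' bond of ring A. In the forward sense a Lewis acid opens the epoxide A1 at its tertiary carbon and the trisubstituted alkene closes the ring to the hydroxy acetate A2.
- For it: two stereocentres come from one through a chair transition state, the material is cheap, and the risk lies at the very start of the synthesis. On that last point it is stronger than the chosen plan, which carries its risk late.
- Against it: the step answers two of seven stereocentres and none of the ring-B problems. The quaternary oxirane carbon, the C8 carbinol and both anti carbinols are left to later chemistry that this strategy does not specify. Proton loss from the cyclised cation is also not regiocontrolled.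
- Comparison: for ring A nothing shorter is available, and the chosen route uses the same transformation as a supporting step (A1 and A2 are identical with 2 and 3). What the chosen strategy adds is a solution for ring B.

Alternative 2: The disconnection is the C9=C10 alkene. In the forward sense ring-closing metathesis of the silylene-tethered diene A3 gives the seven-membered dioxasilepine A4, in which the new trisubstituted alkene can only be Z.
- For it: the geometry is guaranteed by ring size. This is stronger than the chosen route, where 9Z depends on the stereospecificity of a hydroalumination, an iodination and a cross-coupling.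
- Against it: A3 already contains ring B with C8, C1, C2, C3 and C6 in place, so the hard part must be solved by other means. The metathesis must form a trisubstituted alkene next to a quaternary oxirane carbon. After A4 the tether has to be opened, the allylic alcohol oxidised to a Z α-methyl enal that isomerises easily, and C11=C12 built by an olefination close to the epimerisable C1'.
- Comparison: that is at least five operations and three extra silyl ethers for what the chosen route does in two steps, and the strategic weight falls on a bond that is not the difficult one.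

Alternative 3: The disconnection is the pair of C–O bonds at C3 and C6. In the forward sense photooxygenation of the cis-dihydrodiol acetonide A5 gives the endoperoxide A6 by [4+2] addition anti to the acetonide.
- For it: both ring carbinols arise at once, cis to each other and anti to the C1 and C2 oxygens, with absolute configuration from an enzyme. On C3 and C6 this is stronger than two hydride reductions whose facial sense must be steered.
- Against it: the C1 and C2 oxygens of A6 are cis, so they cannot close to an oxirane directly. C2 must first be inverted and then displaced by a tertiary alkoxide. The ester on C1 must be turned into the C8 carbinol with the whole chain by addition to a neopentyl aldehyde, with no clear control. The microbial oxidation needs a benzoate that already carries C7, which is not an off-the-shelf substrate. Peroxide cleavage and protecting-group changes add length.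
- Comparison: the chosen route also takes ring B from an arene, but from a commercial one, and sets C1 and C2 under the control of C8 in one step.

Key step: step 15

## Route

Remark: atom numbers are those of the analysis. Ar = 4-{[(tert-butyldimethylsilyl)oxy]methyl}-5-methoxy-2-[(triisopropylsilyl)oxy]phenyl. RA = (1S,5R)-2,6,6-trimethyl-5-[(triethylsilyl)oxy]cyclohex-2-en-1-yl. In step 11 the ligand antipode is defined by the aldehyde face it must attack (Si); (S,S)-ProPhenol is assumed to be that antipode, by analogy with Re-face addition under the (R,R)-ligand.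

Step 1
Reactants: 1 geranyl acetate
Product: 2 (R)-6,7-epoxygeranyl acetate
Conditions: D-fructose-derived Shi ketone (30 mol %), Oxone, K2CO3, Bu4NHSO4, MeCN–dimethoxymethane–aq. buffer (pH 10.5), 0 °C
Reagents that add atoms: Oxone (potassium peroxymonosulfate), [K+].[O-]S(=O)(=O)OO
Why: Shi asymmetric epoxidation; the dioxirane takes the electron-rich 6,7-alkene because the 2,3-alkene is deactivated by the allylic acetate, and the spiro transition state of the D-fructose-derived ketone should give the (R)-oxirane, which becomes C5'.

Step 2
Reactants: 2 (R)-6,7-epoxygeranyl acetate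
Product: 3 [(1S,5R)-5-hydroxy-2,6,6-trimethylcyclohex-2-en-1-yl]methyl acetate
Conditions: ZrCl4 (1.1 equiv), CH2Cl2, −20 → 0 °C
Reagents that add atoms: none
Why: Lewis-acid-initiated epoxide–olefin cation cyclisation; the oxirane opens at its tertiary carbon and the E alkene closes through a chair transition state with the C–O bond and the CH2OAc group equatorial, which sets C1' cis to the retained C5' carbinol; loss of a ring CH2 proton should give the endocyclic alkene.

Step 3
Reactants: 3 [(1S,5R)-5-hydroxy-2,6,6-trimethylcyclohex-2-en-1-yl]methyl acetate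
Product: 4 RA-CH2OAc, the triethylsilyl ether of 3
Conditions: TESOTf, 2,6-lutidine, CH2Cl2, −78 → 0 °C
Reagents that add atoms: triethylsilyl triflate, CC[Si](CC)(CC)OS(=O)(=O)C(F)(F)F
Why: Silylation of a hindered secondary alcohol with a silyl triflate; TES is chosen because it can later be removed from this neopentyl position by buffered fluoride.

Step 4
Reactants: 4 RA-CH2OAc
Product: 5 RA-CH2OH
Conditions: K2CO3 (cat.), MeOH, 0 °C → rt
Reagents that add atoms: none
Why: Base-catalysed transesterification of the primary acetate; the hindered secondary TES ether should be stable to methanolic carbonate.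

Step 5
Reactants: 5 RA-CH2OH
Product: 6 RA-CHO
Conditions: Dess–Martin periodinane, NaHCO3, CH2Cl2, 0 °C
Reagents that add atoms: none
Why: Dess–Martin oxidation under buffered, non-basic conditions, so that C1' is not epimerised and the β,γ-alkene stays out of conjugation; the aldehyde is used at once.

Step 6
Reactants: 6 RA-CHO
Product: 7 pinacol (E)-2-(RA)ethenylboronate
Conditions: Cl2CHBpin, CrCl2, LiI, THF, rt
Reagents that add atoms: 2-(dichloromethyl)-4,4,5,5-tetramethyl-1,3,2-dioxaborolane, ClC(Cl)B1OC(C)(C)C(C)(C)O1
Why: Takai–Utimoto boryl olefination; the gem-dichromium reagent adds to the aldehyde and eliminates to the E alkenylboronate (C11=C12) under non-basic conditions that should leave C1' untouched.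

Step 7
Reactants: 8 4-bromo-2,5-dimethoxybenzaldehyde
Product: 9 4-bromo-2-hydroxy-5-methoxybenzaldehyde
Conditions: BCl3, CH2Cl2, −78 → 0 °C
Reagents that add atoms: none
Why: Chelation-assisted ether cleavage; boron bound to the formyl oxygen cleaves only the ortho methyl ether, and the methyl ether that becomes the C3 oxygen survives.

Step 8
Reactants: 9 4-bromo-2-hydroxy-5-methoxybenzaldehyde
Product: 10 4-bromo-5-methoxy-2-[(triisopropylsilyl)oxy]benzaldehyde
Conditions: TIPSCl, imidazole, DMAP (cat.), DMF, rt
Reagents that add atoms: triisopropylsilyl chloride, CC(C)[Si](Cl)(C(C)C)C(C)C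
Why: Silylation of the phenol; the bulky TIPS group should not migrate to a neighbouring alkoxide in steps 11 and 12 and is cleaved by fluoride before alkyl silyl ethers.

Step 9
Reactants: 10 4-bromo-5-methoxy-2-[(triisopropylsilyl)oxy]benzaldehyde
Product: 11 4-(hydroxymethyl)-5-methoxy-2-[(triisopropylsilyl)oxy]benzaldehyde
Conditions: Bu3SnCH2OH, Pd(PPh3)4 (5 mol %), 1,4-dioxane, 90 °C
Reagents that add atoms: (tributylstannyl)methanol, CCCC[Sn](CCCC)(CCCC)CO
Why: Stille hydroxymethylation; the bromide para to the formyl group is activated for oxidative addition, and the neutral conditions tolerate the aldehyde and the aryl silyl ether.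

Step 10
Reactants: 11 4-(hydroxymethyl)-5-methoxy-2-[(triisopropylsilyl)oxy]benzaldehyde
Product: 12 Ar-CHO
Conditions: TBSCl, imidazole, CH2Cl2, 0 °C → rt
Reagents that add atoms: tert-butyldimethylsilyl chloride, CC(C)(C)[Si](C)(C)Cl
Why: Standard silylation of a primary benzylic alcohol; this protects the C7 oxygen until the last step.

Step 11
Reactants: 12 Ar-CHO
Product: 13 (1S)-1-Ar-but-2-yn-1-ol
Conditions: propyne (excess), Me2Zn, (S,S)-ProPhenol (20 mol %), Ph3P=O (40 mol %), toluene, 0–4 °C
Reagents that add atoms: propyne, CC#C
Why: Zinc–ProPhenol catalysed asymmetric alkynylation of an aromatic aldehyde; the dinuclear zinc complex holds the aldehyde and the alkynylzinc together and the ligand antipode that adds to the Si face gives the (S)-carbinol, which is C8.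

Step 12
Reactants: 13 (1S)-1-Ar-but-2-yn-1-ol
Product: 15 (1S,2Z)-1-Ar-3-iodobut-2-en-1-ol, via cyclic alkenylalanate 14 (not isolated)
Conditions: Red-Al, THF, 0 °C → rt; EtOAc, −78 °C; then I2, THF, −78 → 0 °C
Reagents that add atoms: iodine, II
Why: Alkoxide-directed trans-hydroalumination places aluminium on the distal alkyne carbon in a five-membered oxaluminacycle; iodinolysis with retention gives the γ-iodo allylic alcohol with iodine cis to the carbinol.

Step 13
Reactants: 15 (1S,2Z)-1-Ar-3-iodobut-2-en-1-ol; 7 pinacol (E)-2-(RA)ethenylboronate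
Product: 16 (1S,2Z,4E)-1-Ar-3-methyl-5-(RA)penta-2,4-dien-1-ol
Conditions: Pd(dppf)Cl2·CH2Cl2 (5 mol %), AsPh3, Cs2CO3, DMF–THF–H2O, rt
Reagents that add atoms: none
Why: Suzuki–Miyaura alkenyl–alkenyl coupling; both partners react with retention, so the iodine position becomes the 9Z junction and the boronate geometry becomes 11E; the free carbinol and all silyl ethers are tolerated at room temperature.

Step 14
Reactants: 16 (1S,2Z,4E)-1-Ar-3-methyl-5-(RA)penta-2,4-dien-1-ol
Product: 18 quinone monoketal (2-substituted 4,4-dimethoxy-5-(silyloxymethyl)cyclohexa-2,5-dienone), via phenol 17 (not isolated)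
Conditions: TBAF (1.05 equiv), THF, −20 °C; then MeOH, NaHCO3, PhI(OAc)2, −20 → 0 °C
Reagents that add atoms: methanol, CO
Why: Fluoride cleaves the aryl O–Si bond much faster than the alkyl silyl ethers; iodine(III) oxidation of the p-methoxyphenol with capture by methanol at the methoxy-bearing carbon gives the quinone monoketal. The phenol is not isolated because o-hydroxybenzyl allylic alcohols lose water to o-quinone methides.

Step 15
Reactants: 18 quinone monoketal
Product: 20 epoxy enone dimethyl ketal (C1–C2 oxirane as in 24), via sodium peroxy enolate 19 (not isolated)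
Conditions: Ph3COOH (1.5 equiv), NaHMDS (2.5 equiv), toluene, −78 → −40 °C
Reagents that add atoms: trityl hydroperoxide, OOC(c1ccccc1)(c2ccccc2)c3ccccc3
Why: NaHMDS forms the sodium alkoxide of the C8 carbinol and sodium trityl peroxide, which aggregate in toluene. The peroxide oxygen adds in conjugate fashion to C2, the unsubstituted β-carbon of the C6 enone arm, to give enolate 19; the enolate carbon C1 then displaces trityloxide from the proximal peroxide oxygen. The closest known reaction is the Weitz–Scheffer epoxidation in its hydroxyl-directed form on quinone monoketals that carry an allylic hydroxyl. The oxirane closes in 3-exo-tet mode. C2 is set in the addition by C8: the reactive rotamer has the C8–H bond in the dienone plane next to the C6 carbonyl, which avoids strain between the dienyl group and that carbonyl, so the O–Na group lies under C2 and the dienyl group above it. The peroxide bound to that sodium reaches C2 through a six-membered array on the face that leads to the oxirane of 24. C1 is set by the closure, because the C2–O–O unit can only reach C1 on the face it already occupies. Site selectivity comes from the other arm, whose β-carbon C4 is fully substituted and lies next to the ketal; the nucleophilic oxidant ignores the unactivated diene and ring-A alkene, and the ketal prevents rearomatisation.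

Step 16
Reactants: 20 epoxy enone dimethyl ketal
Product: 21 C6 allylic alcohol (C6–OH anti to the oxirane oxygen)
Conditions: DIBAL-H (3.5 equiv), THF, −78 °C
Reagents that add atoms: none
Why: Chelation- and epoxide-directed 1,2-reduction. The C8 aluminium alkoxide chelates the C6 carbonyl and only attack from the oxirane face lets that chelate tighten into a cis-fused ring; the C8 chain on quaternary C1 covers the other face; and aluminium bound to the oxirane oxygen delivers hydride on its own side.

Step 17
Reactants: 21 C6 allylic alcohol
Product: 22 C3 enone (4-hydroxy-5,6-epoxycyclohex-2-enone core)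
Conditions: Montmorillonite K10, wet CH2Cl2, rt
Reagents that add atoms: water, O
Why: Mild acid hydrolysis of an allylic dimethyl ketal on an acidic clay. The oxocarbenium ion at C3 is stabilised by the C4=C5 alkene, whereas ionisation at C8 or C6 is disfavoured by the adjacent oxirane carbon.

Step 18
Reactants: 22 C3 enone
Product: 23 bis-silyl ether of 24
Conditions: DIBAL-H (5 equiv), THF, −78 °C
Reagents that add atoms: none
Why: Epoxide-directed DIBAL reduction. Aluminium coordinated to the oxirane oxygen next to C3 should deliver hydride syn to the oxirane, the sense expected for DIBAL with cyclic α,β-epoxy ketones, giving the C3 carbinol anti to the oxirane and cis to C6–OH; DIBAL reduces enones in 1,2 fashion.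

Step 19
Reactants: 23 bis-silyl ether of 24
Product: 24 target CNP0389279.1
Conditions: HF·pyridine, pyridine, THF, 0 °C → rt
Reagents that add atoms: none
Why: Fluoride-mediated desilylation of the primary TBS and secondary TES ethers. The pyridine buffer keeps the oxirane and the allylic carbinols from acid-promoted opening, and the medium is not basic enough for Payne migration.

## Compound list

1 | geranyl acetate, (2E)-3,7-dimethylocta-2,6-dien-1-yl acetate | CC(C)=CCC/C(C)=C/COC(C)=O | starting material
2 | (2E)-5-[(2R)-3,3-dimethyloxiran-2-yl]-3-methylpent-2-en-1-yl acetate | CC1(C)O[C@@H]1CC/C(C)=C/COC(C)=O | intermediate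
3 | [(1S,5R)-5-hydroxy-2,6,6-trimethylcyclohex-2-en-1-yl]methyl acetate (OH and CH2OAc cis) | CC1=CC[C@@H](O)C(C)(C)[C@H]1COC(C)=O | intermediate
4 | [(1S,5R)-2,6,6-trimethyl-5-(triethylsilyloxy)cyclohex-2-en-1-yl]methyl acetate | CC1=CC[C@@H](O[Si](CC)(CC)CC)C(C)(C)[C@H]1COC(C)=O | intermediate
5 | [(1S,5R)-2,6,6-trimethyl-5-(triethylsilyloxy)cyclohex-2-en-1-yl]methanol | CC1=CC[C@@H](O[Si](CC)(CC)CC)C(C)(C)[C@H]1CO | intermediate
6 | (1S,5R)-2,6,6-trimethyl-5-(triethylsilyloxy)cyclohex-2-ene-1-carbaldehyde | CC1=CC[C@@H](O[Si](CC)(CC)CC)C(C)(C)[C@H]1C=O | intermediate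
7 | 4,4,5,5-tetramethyl-2-{(E)-2-[(1S,5R)-2,6,6-trimethyl-5-(triethylsilyloxy)cyclohex-2-en-1-yl]ethenyl}-1,3,2-dioxaborolane | CC1=CC[C@@H](O[Si](CC)(CC)CC)C(C)(C)[C@H]1/C=C/B2OC(C)(C)C(C)(C)O2 | intermediate
8 | 4-bromo-2,5-dimethoxybenzaldehyde | COc1cc(C=O)c(OC)cc1Br | starting material
9 | 4-bromo-2-hydroxy-5-methoxybenzaldehyde | COc1cc(C=O)c(O)cc1Br | intermediate
10 | 4-bromo-5-methoxy-2-[(triisopropylsilyl)oxy]benzaldehyde | COc1cc(C=O)c(O[Si](C(C)C)(C(C)C)C(C)C)cc1Br | intermediate
11 | 4-(hydroxymethyl)-5-methoxy-2-[(triisopropylsilyl)oxy]benzaldehyde | COc1cc(C=O)c(O[Si](C(C)C)(C(C)C)C(C)C)cc1CO | intermediate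
12 | 4-{[(tert-butyldimethylsilyl)oxy]methyl}-5-methoxy-2-[(triisopropylsilyl)oxy]benzaldehyde | COc1cc(C=O)c(O[Si](C(C)C)(C(C)C)C(C)C)cc1CO[Si](C)(C)C(C)(C)C | intermediate
13 | (1S)-1-(4-{[(tert-butyldimethylsilyl)oxy]methyl}-5-methoxy-2-[(triisopropylsilyl)oxy]phenyl)but-2-yn-1-ol | CC#C[C@H](O)c1cc(OC)c(CO[Si](C)(C)C(C)(C)C)cc1O[Si](C(C)C)(C(C)C)C(C)C | intermediate
14 | sodium (5S)-5-aryl-2,2-bis(2-methoxyethoxy)-3-methyl-2,5-dihydro-1,2-oxaluminol-2-uide (aryl = Ar; cyclic alkenylalanate, not isolated) | CC1=C[C@@H](c2cc(OC)c(CO[Si](C)(C)C(C)(C)C)cc2O[Si](C(C)C)(C(C)C)C(C)C)O[Al-]1(OCCOC)OCCOC.[Na+] | intermediate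
15 | (1S,2Z)-1-(4-{[(tert-butyldimethylsilyl)oxy]methyl}-5-methoxy-2-[(triisopropylsilyl)oxy]phenyl)-3-iodobut-2-en-1-ol | C/C(I)=C/[C@H](O)c1cc(OC)c(CO[Si](C)(C)C(C)(C)C)cc1O[Si](C(C)C)(C(C)C)C(C)C | intermediate
16 | (1S,2Z,4E)-1-(4-{[(tert-butyldimethylsilyl)oxy]methyl}-5-methoxy-2-[(triisopropylsilyl)oxy]phenyl)-3-methyl-5-[(1S,5R)-2,6,6-trimethyl-5-(triethylsilyloxy)cyclohex-2-en-1-yl]penta-2,4-dien-1-ol | CC1=CC[C@@H](O[Si](CC)(CC)CC)C(C)(C)[C@H]1/C=C/C(C)=C\[C@H](O)c2cc(OC)c(CO[Si](C)(C)C(C)(C)C)cc2O[Si](C(C)C)(C(C)C)C(C)C | intermediate
17 | 5-{[(tert-butyldimethylsilyl)oxy]methyl}-2-{(1S,2Z,4E)-1-hydroxy-3-methyl-5-[(1S,5R)-2,6,6-trimethyl-5-(triethylsilyloxy)cyclohex-2-en-1-yl]penta-2,4-dien-1-yl}-4-methoxyphenol (not isolated) | CC1=CC[C@@H](O[Si](CC)(CC)CC)C(C)(C)[C@H]1/C=C/C(C)=C\[C@H](O)c2cc(OC)c(CO[Si](C)(C)C(C)(C)C)cc2O | intermediate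
18 | 5-{[(tert-butyldimethylsilyl)oxy]methyl}-2-{(1S,2Z,4E)-1-hydroxy-3-methyl-5-[(1S,5R)-2,6,6-trimethyl-5-(triethylsilyloxy)cyclohex-2-en-1-yl]penta-2,4-dien-1-yl}-4,4-dimethoxycyclohexa-2,5-dien-1-one | CC1=CC[C@@H](O[Si](CC)(CC)CC)C(C)(C)[C@H]1/C=C/C(C)=C\[C@H](O)C2=CC(OC)(OC)C(CO[Si](C)(C)C(C)(C)C)=CC2=O | intermediate
19 | sodium dienolate of 18 carrying a trityldioxy group on C2, on the face of the later oxirane oxygen (β-peroxy enolate, not isolated) | CC1=CC[C@@H](O[Si](CC)(CC)CC)C(C)(C)[C@H]1/C=C/C(C)=C\[C@H](O)C2=C([O-])C=C(CO[Si](C)(C)C(C)(C)C)C(OC)(OC)[C@@H]2OOC(c3ccccc3)(c4ccccc4)c5ccccc5.[Na+] | intermediate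
20 | (1S,6R)-4-{[(tert-butyldimethylsilyl)oxy]methyl}-1-{(1S,2Z,4E)-1-hydroxy-3-methyl-5-[(1S,5R)-2,6,6-trimethyl-5-(triethylsilyloxy)cyclohex-2-en-1-yl]penta-2,4-dien-1-yl}-5,5-dimethoxy-7-oxabicyclo[4.1.0]hept-3-en-2-one | CC1=CC[C@@H](O[Si](CC)(CC)CC)C(C)(C)[C@H]1/C=C/C(C)=C\[C@H](O)[C@]23O[C@H]2C(OC)(OC)C(CO[Si](C)(C)C(C)(C)C)=CC3=O | intermediate
21 | (1R,2S,6R)-4-{[(tert-butyldimethylsilyl)oxy]methyl}-1-{(1S,2Z,4E)-1-hydroxy-3-methyl-5-[(1S,5R)-2,6,6-trimethyl-5-(triethylsilyloxy)cyclohex-2-en-1-yl]penta-2,4-dien-1-yl}-5,5-dimethoxy-7-oxabicyclo[4.1.0]hept-3-en-2-ol | CC1=CC[C@@H](O[Si](CC)(CC)CC)C(C)(C)[C@H]1/C=C/C(C)=C\[C@H](O)[C@]23O[C@H]2C(OC)(OC)C(CO[Si](C)(C)C(C)(C)C)=C[C@@H]3O | intermediate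
22 | (1R,5S,6R)-3-{[(tert-butyldimethylsilyl)oxy]methyl}-5-hydroxy-6-{(1S,2Z,4E)-1-hydroxy-3-methyl-5-[(1S,5R)-2,6,6-trimethyl-5-(triethylsilyloxy)cyclohex-2-en-1-yl]penta-2,4-dien-1-yl}-7-oxabicyclo[4.1.0]hept-3-en-2-one | CC1=CC[C@@H](O[Si](CC)(CC)CC)C(C)(C)[C@H]1/C=C/C(C)=C\[C@H](O)[C@]23O[C@H]2C(=O)C(CO[Si](C)(C)C(C)(C)C)=C[C@@H]3O | intermediate
23 | (1R,2S,5R,6S)-4-{[(tert-butyldimethylsilyl)oxy]methyl}-1-{(1S,2Z,4E)-1-hydroxy-3-methyl-5-[(1S,5R)-2,6,6-trimethyl-5-(triethylsilyloxy)cyclohex-2-en-1-yl]penta-2,4-dien-1-yl}-7-oxabicyclo[4.1.0]hept-3-ene-2,5-diol | CC1=CC[C@@H](O[Si](CC)(CC)CC)C(C)(C)[C@H]1/C=C/C(C)=C\[C@H](O)[C@]23O[C@H]2[C@H](O)C(CO[Si](C)(C)C(C)(C)C)=C[C@@H]3O | intermediate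
24 | (1R,2S,5R,6S)-1-{(1S,2Z,4E)-1-hydroxy-5-[(1S,5R)-5-hydroxy-2,6,6-trimethylcyclohex-2-en-1-yl]-3-methylpenta-2,4-dien-1-yl}-4-(hydroxymethyl)-7-oxabicyclo[4.1.0]hept-3-ene-2,5-diol | CC1=CC[C@@H](O)C(C)(C)[C@H]1/C=C/C(C)=C\[C@H](O)[C@]12O[C@H]1[C@H](O)C(CO)=C[C@@H]2O | target

## Step count and least certain steps

Total: 19 steps. Longest linear sequence: 13 steps (steps 7–12 and 13–19 from 8; the branch from 1, steps 1–6 and 13–19, is equally long).

**Step 15 (key step).** The most likely failure is loss of facial control. If the alkoxide chelates the C6 carbonyl in the dienone plane instead of carrying the peroxide, the dienyl group lies under C2 and a peroxide that is not bound to the alkoxide attacks from the other face. Payne migration of the C8 alkoxide in the product is a second risk if the mixture warms. The fallback moves the epoxidation ahead of the fragment coupling and puts it under reagent control. It sets out from 15. Fluoride removes the aryl silyl group to give the iodoalkenyl phenol F1. Iodine(III) oxidation in methanol gives the iodoalkenyl quinone monoketal F2. Tartrate-mediated nucleophilic epoxidation (trityl hydroperoxide, NaHMDS, diisopropyl tartrate, the antipode chosen in a matched/mismatched test on this inexpensive substrate) gives the epoxy enone iodide F3, whose diastereomers can be separated. Suzuki coupling of F3 with 7 under the conditions of step 13 comes back to the route at 20.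

**Step 18.** The likely failure is hydride attack on C3 anti to the oxirane C–O bond, which gives the C3 epimer, if coordination of aluminium to the oxirane does not dominate. The fallback sets out from the C3-epimeric diol F4 obtained in that case. A Mitsunobu reaction with 4-nitrobenzoic acid at the C3 hydroxyl, the only carbinol not flanked by the quaternary C1, gives the inverted 4-nitrobenzoate F5. Methanolysis with K2CO3 in methanol at 0 °C comes back to the route at 23.

**Step 14.** The likely failure is loss of water from the transient phenol 17 to an o-quinone methide, followed by electrocyclisation to a chromene; partial cleavage of the alkyl silyl ethers is a lesser risk. The fallback changes the order of events. It sets out from 15 and uses the same two operations as above to reach the iodoalkenyl phenol F1 and the iodoalkenyl quinone monoketal F2, which lack the dienyl unit that drives dehydration. Suzuki coupling of F2 with 7 then comes back to the route at 18.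

**Step 2.** The likely failure is unselective termination of the cyclised cation: proton loss to the exocyclic alkene, capture by the hydroxyl to a bicyclic ether, or capture by chloride. The fallback replaces the cation by a radical. It sets out from 2. Titanocene(III) chloride (from Cp2TiCl2 and Mn, THF) opens the oxirane homolytically and the radical cyclises to the exocyclic isomer F6 with the same cis relationship. Isomerisation of the exocyclic alkene into the ring with catalytic RhCl3 hydrate in ethanol comes back to the route at 3.

**Step 11.** The likely failure is low enantioselectivity, or the opposite sense of induction, with this ortho-silyloxy aldehyde. The fallback sets the carbinol by reduction. It sets out from 12. Addition of 1-propynylmagnesium bromide gives the racemic carbinol F7. Oxidation with MnO2 gives the ynone F8. Reduction with BH3·SMe2 and the (R)-CBS oxazaborolidine, which treats the aryl group as large and the alkynyl group as small, comes back to the route at 13.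

## Further compounds

F1 | step 15 | 5-{[(tert-butyldimethylsilyl)oxy]methyl}-2-[(1S,2Z)-1-hydroxy-3-iodobut-2-en-1-yl]-4-methoxyphenol | C/C(I)=C/[C@H](O)c1cc(OC)c(CO[Si](C)(C)C(C)(C)C)cc1O
F2 | step 15 | 5-{[(tert-butyldimethylsilyl)oxy]methyl}-2-[(1S,2Z)-1-hydroxy-3-iodobut-2-en-1-yl]-4,4-dimethoxycyclohexa-2,5-dien-1-one | C/C(I)=C/[C@H](O)C1=CC(OC)(OC)C(CO[Si](C)(C)C(C)(C)C)=CC1=O
F3 | step 15 | (1S,6R)-4-{[(tert-butyldimethylsilyl)oxy]methyl}-1-[(1S,2Z)-1-hydroxy-3-iodobut-2-en-1-yl]-5,5-dimethoxy-7-oxabicyclo[4.1.0]hept-3-en-2-one | C/C(I)=C/[C@H](O)[C@]12O[C@H]1C(OC)(OC)C(CO[Si](C)(C)C(C)(C)C)=CC2=O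
F0 | step 14 | none | none
F4 | step 18 | C3 epimer of 23 (C3–OH syn to the oxirane oxygen) | CC1=CC[C@@H](O[Si](CC)(CC)CC)C(C)(C)[C@H]1/C=C/C(C)=C\[C@H](O)[C@]23O[C@H]2[C@@H](O)C(CO[Si](C)(C)C(C)(C)C)=C[C@@H]3O
F5 | step 18 | C3 4-nitrobenzoate of 23 | CC1=CC[C@@H](O[Si](CC)(CC)CC)C(C)(C)[C@H]1/C=C/C(C)=C\[C@H](O)[C@]23O[C@H]2[C@H](OC(=O)c4ccc(cc4)[N+](=O)[O-])C(CO[Si](C)(C)C(C)(C)C)=C[C@@H]3O
F6 | step 2 | [(1S,3R)-3-hydroxy-2,2-dimethyl-6-methylidenecyclohexyl]methyl acetate (exocyclic isomer of 3) | C=C1CC[C@@H](O)C(C)(C)[C@H]1COC(C)=O
F7 | step 11 | racemic 1-(4-{[(tert-butyldimethylsilyl)oxy]methyl}-5-methoxy-2-[(triisopropylsilyl)oxy]phenyl)but-2-yn-1-ol | CC#CC(O)c1cc(OC)c(CO[Si](C)(C)C(C)(C)C)cc1O[Si](C(C)C)(C(C)C)C(C)C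
F8 | step 11 | 1-(4-{[(tert-butyldimethylsilyl)oxy]methyl}-5-methoxy-2-[(triisopropylsilyl)oxy]phenyl)but-2-yn-1-one | CC#CC(=O)c1cc(OC)c(CO[Si](C)(C)C(C)(C)C)cc1O[Si](C(C)C)(C(C)C)C(C)C
A1 | alternative 1 | (R)-6,7-epoxygeranyl acetate (identical with 2) | CC1(C)O[C@@H]1CC/C(C)=C/COC(C)=O
A2 | alternative 1 | cis-hydroxy-α-cyclogeranyl acetate, [(1S,5R)-5-hydroxy-2,6,6-trimethylcyclohex-2-en-1-yl]methyl acetate (identical with 3) | CC1=CC[C@@H](O)C(C)(C)[C@H]1COC(C)=O
A3 | alternative 2 | diisopropylsilylene-tethered diene: ring-B vinyl carbinol (three TBS ethers) linked through Si(iPr)2 to a methallyl ether | C=C[C@H](O[Si](C(C)C)(C(C)C)OCC(C)=C)[C@]12O[C@H]1[C@H](O[Si](C)(C)C(C)(C)C)C(CO[Si](C)(C)C(C)(C)C)=C[C@@H]2O[Si](C)(C)C(C)(C)C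
A4 | alternative 2 | seven-membered 1,3-dioxa-2-silepine with the Z trisubstituted alkene, carrying the protected ring B | C/C3=C/[C@H](O[Si](C(C)C)(C(C)C)OC3)[C@]12O[C@H]1[C@H](O[Si](C)(C)C(C)(C)C)C(CO[Si](C)(C)C(C)(C)C)=C[C@@H]2O[Si](C)(C)C(C)(C)C
A5 | alternative 3 | cis-dihydrodiol acetonide: methyl 1,2-(isopropylidenedioxy)-4-{[(tert-butyldimethylsilyl)oxy]methyl}cyclohexa-3,5-diene-1-carboxylate | COC(=O)[C@]12OC(C)(C)O[C@H]1C=C(CO[Si](C)(C)C(C)(C)C)C=C2
A6 | alternative 3 | endoperoxide (2,3-dioxabicyclo[2.2.2]octene) anti to the acetonide | COC(=O)[C@]12OC(C)(C)O[C@H]1[C@H]3C(CO[Si](C)(C)C(C)(C)C)=C[C@@H]2OO3
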